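**Plan**

- Feature used: the target ring has 25 atoms, the lactone unit C1(=O)–O plus the 23 methylenes C2–C24. The adjacent ring methylenes C15 and C16 can be read as the two alpha carbons of a CH2–SO2–CH2 unit in a ring of 26 atoms.
- Retrosynthesis: C15–C16 is first written as C15=C16. That alkene is cut by a retro-Ramberg–Bäcklund step that places SO2 between C15 and C16. The two C–S bonds are then cut to sulfide and two primary bromides, and last the ester bond C1–O.
- Forward: the chain is joined at the ester (C1–O–C24) and the 26-membered thia-lactone is closed by double S-alkylation (S–C15 and S–C16). Sulfur is oxidised to the sulfone, the ring contracts to 25 atoms with formation of C15=C16, and the alkene is hydrogenated.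
- Stereochemistry: the target has no stereocentre and no double bond. The alkene geometry created in the contraction is erased by the final hydrogenation.

Key step: step 4

Remark: locants C1–C24 follow the hydroxy acid chain (C1 = lactone carbonyl, C24 = OCH2), and ring locants appear only in systematic names. Transient species that form as regio- or stereoisomer mixtures all converge on one product and are not separated.

**Step 1**
Reactants: 1 15-bromopentadecanoic acid; 2 9-bromononan-1-ol
Product: 3 9-bromononyl 15-bromopentadecanoate
Conditions: TsOH·H2O (5 mol %), toluene, reflux, Dean–Stark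
Reagents that add atoms: none
Why: Fischer esterification of an unhindered primary alcohol with a straight-chain acid is driven to completion by azeotropic removal of water, and primary alkyl bromides are stable to catalytic sulfonic acid in hot toluene.

**Step 2**
Reactants: 3 9-bromononyl 15-bromopentadecanoate; 4 sodium sulfide (anhydrous Na2S)
Product: 7 1-oxa-17-thiacyclohexacosan-2-one, via nonyl-end thiolate 5 (not isolated), via acyl-end thiolate 6 (not isolated)
Conditions: Na2S (1.1 equiv), dry DMF, 60 °C, Ar; 3 added by syringe pump over 24 h (about 2 mM final)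
Reagents that add atoms: none
Why: Double SN2 thioetherification under high dilution, in which sulfide displaces one primary bromide to give thiolate 5 or 6, whose intramolecular attack on the remaining unbranched primary bromide should close the 26-membered ring faster than any bimolecular event at millimolar concentration, while the water-free, hydroxide-free medium offers the ester only soft sulfur nucleophiles that should not cleave it.

**Step 3**
Reactants: 7 1-oxa-17-thiacyclohexacosan-2-one
Product: 9 1-oxa-17-thiacyclohexacosan-2-one 17,17-dioxide, via sulfoxide 8 (not isolated)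
Conditions: mCPBA (2.3 equiv), CH2Cl2, 0 °C to rt; aq. Na2SO3/NaHCO3 wash
Reagents that add atoms: mCPBA (3-chloroperoxybenzoic acid), O=C(OO)c1cccc(Cl)c1
Why: Peracid oxidation of a dialkyl sulfide to the sulfone through sulfoxide 8 is fast with slightly more than two equivalents of mCPBA, and a saturated lactone is not attacked by the peracid.

**Step 4**
Reactants: 9 1-oxa-17-thiacyclohexacosan-2-one 17,17-dioxide
Product: 13 (E/Z)-oxacyclopentacos-16-en-2-one, via 16-bromo sulfone 10 (not isolated), via 18-bromo sulfone 11 (not isolated), via episulfone 12 (not isolated)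
Conditions: KOH/Al2O3 (excess), BrCF2CF2Br (3 equiv), t-BuOH/CH2Cl2, 5 °C to rt
Reagents that add atoms: 1,2-dibromo-1,1,2,2-tetrafluoroethane, FC(F)(Br)C(F)(F)Br (its bromine is carried by 10 and 11 only and is lost again before 13)
Why: Ramberg–Bäcklund reaction with in-situ halogenation, a known way to contract macrocyclic sulfones to cycloalkenes: KOH on alumina removes an alpha-sulfonyl proton at C15 or C16, the carbanion takes bromine from BrCF2CF2Br (which collapses to tetrafluoroethene and bromide) to give 10 or 11, and a second deprotonation at the other alpha carbon triggers 1,3-displacement of bromide. That displacement is a 3-exo-tet closure that forms the C15–C16 bond and the thiirane dioxide ring of 12, and loss of SO2 from 12 leaves the C15=C16 alkene in a ring of 25 atoms, so the large ring arises by contraction of the 26-membered one and not by a new macrocyclisation. No stereocentre remains in 13, because cis and trans episulfone only map onto Z and E alkene, and step 5 converts both into the same product. The selectivity needed is reaction at the four alpha-sulfonyl hydrogens in preference to the C2 methylene and the carbonyl of the lactone; it rests on the higher kinetic acidity of alpha-sulfonyl C–H bonds, on the weakly nucleophilic, water-poor hydroxide surface in t-BuOH/CH2Cl2 at low temperature, and on the distance between sulfone and ester (13 methylenes on one side, 8 on the other). Bromination at either alpha carbon converges on 12, and ring closure of the monobromide is expected to outrun a second bromination.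

**Step 5**
Reactants: 13 (E/Z)-oxacyclopentacos-16-en-2-one
Product: 14 24-tetracosanolide (oxacyclopentacosan-2-one)
Conditions: H2 (1 atm), Pd/C (10 wt %), EtOAc, rt
Reagents that add atoms: none
Why: Heterogeneous catalytic hydrogenation adds H2 across the unhindered 1,2-disubstituted C15=C16 bond of both geometric isomers to give one saturated product, and the lactone is inert to H2 over Pd/C under these conditions.

**Compound list**

1 | 15-bromopentadecanoic acid | OC(=O)CCCCCCCCCCCCCCBr | starting material
2 | 9-bromononan-1-ol | OCCCCCCCCCBr | starting material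
3 | 9-bromononyl 15-bromopentadecanoate | O=C(CCCCCCCCCCCCCCBr)OCCCCCCCCCBr | intermediate
4 | sodium sulfide, anhydrous (Na2S) | [Na+].[Na+].[S-2] | starting material
5 | sodium 9-[(15-bromopentadecanoyl)oxy]nonane-1-thiolate (not isolated) | [Na+].[S-]CCCCCCCCCOC(=O)CCCCCCCCCCCCCCBr | intermediate
6 | sodium 15-[(9-bromononyl)oxy]-15-oxopentadecane-1-thiolate (not isolated) | [Na+].[S-]CCCCCCCCCCCCCCC(=O)OCCCCCCCCCBr | intermediate
7 | 1-oxa-17-thiacyclohexacosan-2-one | O=C1CCCCCCCCCCCCCCSCCCCCCCCCO1 | intermediate
8 | 1-oxa-17-thiacyclohexacosan-2-one 17-oxide (racemic at sulfur; not isolated) | O=C1CCCCCCCCCCCCCCS(=O)CCCCCCCCCO1 | intermediate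
9 | 1-oxa-17-thiacyclohexacosan-2-one 17,17-dioxide | O=C1CCCCCCCCCCCCCCS(=O)(=O)CCCCCCCCCO1 | intermediate
10 | 16-bromo-1-oxa-17-thiacyclohexacosan-2-one 17,17-dioxide (bromine on C15 of the chain; racemic; not isolated) | O=C1CCCCCCCCCCCCCC(Br)S(=O)(=O)CCCCCCCCCO1 | intermediate
11 | 18-bromo-1-oxa-17-thiacyclohexacosan-2-one 17,17-dioxide (bromine on C16 of the chain; racemic; not isolated) | O=C1CCCCCCCCCCCCCCS(=O)(=O)C(Br)CCCCCCCCO1 | intermediate
12 | 10-oxa-26-thiabicyclo[23.1.0]hexacosan-11-one 26,26-dioxide (episulfone across C15–C16; cis/trans mixture, racemic; not isolated) | O=C1CCCCCCCCCCCCCC2C(CCCCCCCCO1)S2(=O)=O | intermediate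
13 | (E/Z)-oxacyclopentacos-16-en-2-one (tetracos-15-en-24-olide; E isomer drawn, Z isomer expected alongside) | O=C1CCCCCCCCCCCCC/C=C/CCCCCCCCO1 | intermediate
14 | 24-tetracosanolide (oxacyclopentacosan-2-one; no stereocentre) | O=C1CCCCCCCCCCCCCCCCCCCCCCCO1 | target

**Step count**

Total steps: 5. Longest linear sequence: 5 steps (from 1 or 2 to 14).

**Steps most likely to fail**

Step 4. What may go wrong is saponification of the lactone by the surface hydroxide, enolisation and bromination at C2 next to the lactone carbonyl, or a second bromination at the alpha-sulfonyl carbons before ring closure. The fallback sets out from 7 and places the halogen at the sulfide stage, where only the carbons next to sulfur can react.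
- NCS in CH2Cl2 at 0 °C to rt should chlorinate through the chlorosulfonium salt to give 16-chloro-1-oxa-17-thiacyclohexacosan-2-one F1 and 18-chloro-1-oxa-17-thiacyclohexacosan-2-one F2.
- Without purification, mCPBA in CH2Cl2 should oxidise these through 16-chloro-1-oxa-17-thiacyclohexacosan-2-one 17-oxide F3 and 18-chloro-1-oxa-17-thiacyclohexacosan-2-one 17-oxide F4 to the isolable sulfones 16-chloro-1-oxa-17-thiacyclohexacosan-2-one 17,17-dioxide F5 and 18-chloro-1-oxa-17-thiacyclohexacosan-2-one 17,17-dioxide F6.
- KOt-Bu in dilute THF at −78 to 0 °C then effects the classical Ramberg–Bäcklund reaction of the preformed alpha-chloro sulfones through episulfone 12.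
- This base step contains neither hydroxide nor a halogen source, so enolisation at C2 is reversible and harmless. The fallback comes back to the route at 13.

Step 2. What may go wrong is bimolecular S-alkylation that leads to oligomers, or acyl cleavage of the ester by adventitious hydroxide. The fallback sets out from 2 and 1, forms the C–S bond between two molecules at normal concentration and closes the ring at the ester instead.
- KSAc (potassium thioacetate, CH3COSK) in DMF converts 2 into S-(9-hydroxynonyl) ethanethioate F7.
- NaOH in degassed MeOH/H2O releases sodium 9-hydroxynonane-1-thiolate F8, which alkylates the carboxylate of 1 to give, after acidification, 15-[(9-hydroxynonyl)sulfanyl]pentadecanoic acid F9.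
- Oxone (2KHSO5·KHSO4·K2SO4) in MeOH/THF/H2O oxidises F9 through 15-(9-hydroxynonane-1-sulfinyl)pentadecanoic acid F10 to 15-(9-hydroxynonane-1-sulfonyl)pentadecanoic acid F11.
- Yamaguchi macrolactonisation follows: 2,4,6-trichlorobenzoyl chloride and Et3N in THF give 15-(9-hydroxynonane-1-sulfonyl)pentadecanoic 2,4,6-trichlorobenzoic anhydride F12, which is added slowly to DMAP in hot toluene.
- The fallback comes back to the route at sulfone 9, so step 3 is not needed.

Step 5. What may go wrong is deactivation of the palladium surface by traces of sulfur-containing material carried over from steps 2 to 4, so that hydrogen uptake stalls. The fallback sets out from 13 and replaces the metal-catalysed reduction by diimide, generated from TsNHNH2 and NaOAc in refluxing THF/H2O. Diimide is insensitive to sulfur and does not touch the lactone. The fallback comes back at 14 and makes no new compound (entry F0).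

**Further compounds**

F1 | step 4 | 16-chloro-1-oxa-17-thiacyclohexacosan-2-one | O=C1CCCCCCCCCCCCCC(Cl)SCCCCCCCCCO1
F2 | step 4 | 18-chloro-1-oxa-17-thiacyclohexacosan-2-one | O=C1CCCCCCCCCCCCCCSC(Cl)CCCCCCCCO1
F3 | step 4 | 16-chloro-1-oxa-17-thiacyclohexacosan-2-one 17-oxide | O=C1CCCCCCCCCCCCCC(Cl)S(=O)CCCCCCCCCO1
F4 | step 4 | 18-chloro-1-oxa-17-thiacyclohexacosan-2-one 17-oxide | O=C1CCCCCCCCCCCCCCS(=O)C(Cl)CCCCCCCCO1
F5 | step 4 | 16-chloro-1-oxa-17-thiacyclohexacosan-2-one 17,17-dioxide | O=C1CCCCCCCCCCCCCC(Cl)S(=O)(=O)CCCCCCCCCO1
F6 | step 4 | 18-chloro-1-oxa-17-thiacyclohexacosan-2-one 17,17-dioxide | O=C1CCCCCCCCCCCCCCS(=O)(=O)C(Cl)CCCCCCCCO1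
F7 | step 2 | S-(9-hydroxynonyl) ethanethioate | CC(=O)SCCCCCCCCCO
F8 | step 2 | sodium 9-hydroxynonane-1-thiolate | [Na+].[S-]CCCCCCCCCO
F9 | step 2 | 15-[(9-hydroxynonyl)sulfanyl]pentadecanoic acid | OC(=O)CCCCCCCCCCCCCCSCCCCCCCCCO
F10 | step 2 | 15-(9-hydroxynonane-1-sulfinyl)pentadecanoic acid | OC(=O)CCCCCCCCCCCCCCS(=O)CCCCCCCCCO
F11 | step 2 | 15-(9-hydroxynonane-1-sulfonyl)pentadecanoic acid | OC(=O)CCCCCCCCCCCCCCS(=O)(=O)CCCCCCCCCO
F12 | step 2 | 15-(9-hydroxynonane-1-sulfonyl)pentadecanoic 2,4,6-trichlorobenzoic anhydride | O=C(OC(=O)c1c(Cl)cc(Cl)cc1Cl)CCCCCCCCCCCCCCS(=O)(=O)CCCCCCCCCO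
F0 | step 5 | none | none
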